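**Plan**

- Retrosynthesis: the C1 phenol of ring B is masked as a benzyl ether and the C4 methyl ether is traced back to a free phenol; ring B is then cut at C3–C4, C1–C2 and C4–C5.
- Enabling feature: ring B carries OH at C1, the ring A aryloxy group at C2, methyl at C3, OMe at C4, H at C5 and isopropyl at C6. C2–C3 is therefore the triple bond of the ring A aryl prop-1-ynyl ether, and C4, C1, C6 and C5 are the C=O carbon, the benzyloxy carbon, the isopropyl carbon and the CH2 end of an α-benzyloxy vinylketene.
- Forward, ring A arm: carvacrol is O-methylated, formylated para to OMe and oxidised (Baeyer–Villiger) to 2-isopropyl-4-methoxy-5-methylphenol, which becomes the propynyl ether through its dichlorovinyl ether (5 steps).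
- Forward, ketene arm: triethyl phosphonoacetate undergoes diazo transfer, O–H insertion with benzyl alcohol, olefination of 3-methylbutan-2-one, saponification and conversion to the acid chloride (5 steps).
- Ring B is the only ring built; the benzannulation joins the two arms, then O-methylation at C4 and hydrogenolysis at C1 finish the route.
- Stereochemistry: the target is achiral and has no stereocentre; only regiochemistry must be controlled, and the polarity of the ynol ether in the [2+2] step sets it.

Key step: step 11

Remark: the olefination is expected to give mainly the (Z)-α-benzyloxy enoate, so the ester, acid and acid chloride are written as (Z); any (E) isomer is carried along because both give the same vinylketene.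

**Route**

Step 1
Reactants: 1 carvacrol (5-isopropyl-2-methylphenol)
Product: 2 4-isopropyl-2-methoxy-1-methylbenzene (carvacrol methyl ether)
Conditions: MeI, K2CO3, acetone, reflux
Reagents that add atoms: iodomethane, CI
Why: Williamson ether synthesis on an unhindered phenoxide, with no other group in carvacrol able to react.

Step 2
Reactants: 2 4-isopropyl-2-methoxy-1-methylbenzene
Product: 3 2-isopropyl-4-methoxy-5-methylbenzaldehyde
Conditions: Cl2CHOMe, TiCl4, CH2Cl2, 0 °C; then H2O
Reagents that add atoms: dichloromethyl methyl ether, COC(Cl)Cl; water, O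
Why: Rieche formylation, an electrophilic aromatic substitution that the methoxy group should direct to its para position because the only ortho position is wedged between OMe and isopropyl.

Step 3
Reactants: 3 2-isopropyl-4-methoxy-5-methylbenzaldehyde
Product: 5 2-isopropyl-4-methoxy-5-methylphenol, via aryl formate 4 (not isolated)
Conditions: mCPBA, CH2Cl2, rt; then KOH, MeOH/H2O, rt; HCl work-up
Reagents that add atoms: 3-chloroperoxybenzoic acid (mCPBA), OOC(=O)c1cccc(Cl)c1
Why: Baeyer–Villiger (Dakin-type) oxidation in which the electron-rich aryl group migrates to oxygen to give formate 4, whose saponification frees the phenol.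

Step 4
Reactants: 5 2-isopropyl-4-methoxy-5-methylphenol; 6 trichloroethylene
Product: 7 1-{[(E)-1,2-dichloroethenyl]oxy}-2-isopropyl-4-methoxy-5-methylbenzene
Conditions: K2CO3, DMF, 70 °C
Reagents that add atoms: none
Why: Base-mediated addition of the phenoxide to dichloroacetylene formed in situ from trichloroethylene (net nucleophilic vinylic substitution), the anti addition giving the (E)-dichlorovinyl ether as is usual for phenols.

Step 5
Reactants: 7 1-{[(E)-1,2-dichloroethenyl]oxy}-2-isopropyl-4-methoxy-5-methylbenzene
Product: 10 1-isopropyl-5-methoxy-4-methyl-2-(prop-1-yn-1-yloxy)benzene, via chloroethynyl ether 8 (not isolated), via lithium aryloxyacetylide 9 (not isolated)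
Conditions: n-BuLi (2.2 equiv), THF, −78 → −40 °C; then MeI, HMPA, −78 °C → rt
Reagents that add atoms: iodomethane, CI
Why: Dehydrochlorination by n-BuLi gives chloroalkyne 8, chlorine–lithium exchange gives acetylide 9 and its C-alkylation with MeI gives the ynol ether, the standard dichlorovinyl ether route to alkynyl ethers.

Step 6
Reactants: 11 triethyl phosphonoacetate
Product: 12 ethyl 2-diazo-2-(diethoxyphosphoryl)acetate
Conditions: NaH, THF, 0 °C; 4-acetamidobenzenesulfonyl azide, 0 °C → rt
Reagents that add atoms: 4-acetamidobenzenesulfonyl azide, CC(=O)Nc1ccc(cc1)S(=O)(=O)N=[N+]=[N-]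
Why: Regitz diazo transfer from the sulfonyl azide to the sodium salt of the doubly activated methylene compound.

Step 7
Reactants: 12 ethyl 2-diazo-2-(diethoxyphosphoryl)acetate; 13 benzyl alcohol
Product: 14 ethyl 2-(benzyloxy)-2-(diethoxyphosphoryl)acetate (racemic)
Conditions: Rh2(OAc)4 (1 mol %), toluene, 80 °C
Reagents that add atoms: none
Why: Rhodium-carbenoid O–H insertion into benzyl alcohol, a standard route to 2-alkoxyphosphonoacetates; the new stereocentre is racemic and disappears in step 8.

Step 8
Reactants: 14 ethyl 2-(benzyloxy)-2-(diethoxyphosphoryl)acetate; 15 3-methylbutan-2-one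
Product: 16 ethyl (Z)-2-(benzyloxy)-3,4-dimethylpent-2-enoate
Conditions: NaH, THF, 0 °C → 65 °C
Reagents that add atoms: none
Why: Horner–Wadsworth–Emmons olefination of a ketone with an α-alkoxy phosphonate anion, expected to place the larger isopropyl group trans to the ester; no stereocentre is formed and the alkene geometry is erased in step 11.

Step 9
Reactants: 16 ethyl (Z)-2-(benzyloxy)-3,4-dimethylpent-2-enoate
Product: 17 (Z)-2-(benzyloxy)-3,4-dimethylpent-2-enoic acid
Conditions: LiOH, THF/MeOH/H2O, 60 °C; HCl work-up
Reagents that add atoms: lithium hydroxide (its oxygen becomes the carboxyl OH), [Li+].[OH-]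
Why: Saponification of the ethyl ester, to which the benzyl enol ether and the tetrasubstituted alkene are inert.

Step 10
Reactants: 17 (Z)-2-(benzyloxy)-3,4-dimethylpent-2-enoic acid
Product: 18 (Z)-2-(benzyloxy)-3,4-dimethylpent-2-enoyl chloride
Conditions: (COCl)2, DMF (cat.), CH2Cl2, 0 °C → rt; concentrated and used crude
Reagents that add atoms: oxalyl chloride, O=C(Cl)C(=O)Cl
Why: Acid chloride formation through the Vilsmeier-type chloroiminium species from oxalyl chloride and DMF, under anhydrous conditions that the acceptor-deactivated enol ether should tolerate.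

Step 11
Reactants: 18 (Z)-2-(benzyloxy)-3,4-dimethylpent-2-enoyl chloride; 10 1-isopropyl-5-methoxy-4-methyl-2-(prop-1-yn-1-yloxy)benzene
Product: 23 4-(benzyloxy)-5-isopropyl-3-(2-isopropyl-4-methoxy-5-methylphenoxy)-2-methylphenol, via vinylketene 19 (not isolated), via cyclobutenone 20 (not isolated), via dienylketene 21 (not isolated), via cyclohexadienone 22 (not isolated)
Conditions: Et3N, toluene, rt (18 added slowly to 10 and Et3N), then 110 °C
Reagents that add atoms: none
Why: Et3N takes HCl out of 18 by 1,4-elimination through the γ-methyl group (the isopropyl methine C–H lies in the alkene plane to escape allylic strain and is kinetically inert), giving the α-benzyloxy vinylketene 19, which adds through its ketene C=C to ynol ether 10 in a [2+2] cycloaddition to give cyclobutenone 20 with the new bonds C3–C4 and C1–C2. On heating, 20 opens in a four-electron conrotatory electrocyclic reaction in which the benzyloxy donor turns outward and the alkenyl group inward, so that the (Z)-dienylketene 21 forms, and six-electron disrotatory electrocyclisation between the ketene carbon and the CH2 terminus (C4–C5) closes ring B as cyclohexadienone 22, which tautomerises to phenol 23. The closest known reaction type is the Danheiser benzannulation of vinylketenes with alkoxyalkynes, whose second half is the thermal rearrangement of a 4-alkenyl-4-alkoxycyclobutenone (Moore rearrangement), and the ketene is released by the amine dehydrochlorination used routinely for alkoxyketenes and vinylketenes. Ring B is the only ring closed and its mode of closure is a thermal six-electron electrocyclisation; 23 has no stereocentre, since the quaternary carbon of racemic 20 becomes trigonal on ring opening. The step needs [2+2] regioselectivity, which the ynol ether secures because its nucleophilic methyl-bearing carbon attacks the electrophilic ketene carbonyl carbon and so places methyl at C3 and the aryloxy group at C2, and it needs deprotonation at the methyl and not at the isopropyl group, which the accessibility of the CH3 hydrogens secures. Slow addition of 18 before heating keeps the free ketene concentration low, so that ketene dimerisation and acylation of 23 are held back, and an aryloxyalkyne has no retro-ene pathway that could destroy it at the temperature of the rearrangement.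

Step 12
Reactants: 23 4-(benzyloxy)-5-isopropyl-3-(2-isopropyl-4-methoxy-5-methylphenoxy)-2-methylphenol
Product: 24 2-(benzyloxy)-1-isopropyl-3-(2-isopropyl-4-methoxy-5-methylphenoxy)-5-methoxy-4-methylbenzene
Conditions: MeI, K2CO3, DMF, rt
Reagents that add atoms: iodomethane, CI
Why: Williamson O-methylation of the only free phenol, which is flanked by methyl and hydrogen and therefore accessible, while the benzyl and diaryl ethers are inert.

Step 13
Reactants: 24 2-(benzyloxy)-1-isopropyl-3-(2-isopropyl-4-methoxy-5-methylphenoxy)-5-methoxy-4-methylbenzene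
Product: 25 6-isopropyl-2-(2-isopropyl-4-methoxy-5-methylphenoxy)-4-methoxy-3-methylphenol (CNP0271085.0)
Conditions: H2 (1 atm), Pd/C, EtOAc/EtOH, rt
Reagents that add atoms: none
Why: Hydrogenolysis of the benzylic C–O bond on palladium, which leaves the aryl methyl ethers, the diaryl ether and both arenes untouched at room temperature.

**Compound list**

1 | carvacrol (5-isopropyl-2-methylphenol) | Cc1ccc(C(C)C)cc1O | starting material
2 | 4-isopropyl-2-methoxy-1-methylbenzene | COc1cc(C(C)C)ccc1C | intermediate
3 | 2-isopropyl-4-methoxy-5-methylbenzaldehyde | COc1cc(C(C)C)c(C=O)cc1C | intermediate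
4 | 2-isopropyl-4-methoxy-5-methylphenyl formate | COc1cc(C(C)C)c(OC=O)cc1C | intermediate
5 | 2-isopropyl-4-methoxy-5-methylphenol | COc1cc(C(C)C)c(O)cc1C | intermediate
6 | trichloroethylene | ClC=C(Cl)Cl | starting material
7 | 1-{[(E)-1,2-dichloroethenyl]oxy}-2-isopropyl-4-methoxy-5-methylbenzene | COc1cc(C(C)C)c(O/C(Cl)=C\Cl)cc1C | intermediate
8 | 1-[(chloroethynyl)oxy]-2-isopropyl-4-methoxy-5-methylbenzene | COc1cc(C(C)C)c(OC#CCl)cc1C | intermediate
9 | lithium 2-(2-isopropyl-4-methoxy-5-methylphenoxy)ethynide | COc1cc(C(C)C)c(OC#C[Li])cc1C | intermediate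
10 | 1-isopropyl-5-methoxy-4-methyl-2-(prop-1-yn-1-yloxy)benzene | COc1cc(C(C)C)c(OC#CC)cc1C | intermediate
11 | triethyl phosphonoacetate | CCOC(=O)CP(=O)(OCC)OCC | starting material
12 | ethyl 2-diazo-2-(diethoxyphosphoryl)acetate | CCOC(=O)C(=[N+]=[N-])P(=O)(OCC)OCC | intermediate
13 | benzyl alcohol | OCc1ccccc1 | starting material
14 | ethyl 2-(benzyloxy)-2-(diethoxyphosphoryl)acetate (racemic) | CCOC(=O)C(OCc1ccccc1)P(=O)(OCC)OCC | intermediate
15 | 3-methylbutan-2-one | CC(C)C(C)=O | starting material
16 | ethyl (Z)-2-(benzyloxy)-3,4-dimethylpent-2-enoate | CC(C)/C(C)=C(\OCc1ccccc1)C(=O)OCC | intermediate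
17 | (Z)-2-(benzyloxy)-3,4-dimethylpent-2-enoic acid | CC(C)/C(C)=C(\OCc1ccccc1)C(=O)O | intermediate
18 | (Z)-2-(benzyloxy)-3,4-dimethylpent-2-enoyl chloride | CC(C)/C(C)=C(\OCc1ccccc1)C(=O)Cl | intermediate
19 | 2-(benzyloxy)-3-isopropylbuta-1,3-dien-1-one | CC(C)C(=C)C(OCc1ccccc1)=C=O | intermediate
20 | 4-(benzyloxy)-3-(2-isopropyl-4-methoxy-5-methylphenoxy)-2-methyl-4-(3-methylbut-1-en-2-yl)cyclobut-2-en-1-one (racemic) | O=C1C(C)=C(Oc2cc(C)c(OC)cc2C(C)C)C1(OCc3ccccc3)C(=C)C(C)C | intermediate
21 | (3Z)-4-(benzyloxy)-3-(2-isopropyl-4-methoxy-5-methylphenoxy)-2-methyl-5-(propan-2-yl)hexa-1,3,5-trien-1-one | O=C=C(C)/C(Oc1cc(C)c(OC)cc1C(C)C)=C(OCc1ccccc1)\C(=C)C(C)C | intermediate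
22 | 4-(benzyloxy)-5-isopropyl-3-(2-isopropyl-4-methoxy-5-methylphenoxy)-2-methylcyclohexa-2,4-dien-1-one | O=C1CC(C(C)C)=C(OCc2ccccc2)C(Oc2cc(C)c(OC)cc2C(C)C)=C1C | intermediate
23 | 4-(benzyloxy)-5-isopropyl-3-(2-isopropyl-4-methoxy-5-methylphenoxy)-2-methylphenol | Oc1cc(C(C)C)c(OCc2ccccc2)c(Oc2cc(C)c(OC)cc2C(C)C)c1C | intermediate
24 | 2-(benzyloxy)-1-isopropyl-3-(2-isopropyl-4-methoxy-5-methylphenoxy)-5-methoxy-4-methylbenzene | COc1cc(C(C)C)c(OCc2ccccc2)c(Oc2cc(C)c(OC)cc2C(C)C)c1C | intermediate
25 | 6-isopropyl-2-(2-isopropyl-4-methoxy-5-methylphenoxy)-4-methoxy-3-methylphenol | COc1cc(C(C)C)c(Oc2c(C)c(OC)cc(C(C)C)c2O)cc1C | target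

**Step count and risks**

Total step count: 13. Longest linear sequence: 8 steps (steps 1–5, then 11–13; the arm of steps 6–10 followed by 11–13 is equally long).

Steps most likely to fail:

1. Step 11. The γ-dehydrochlorination of the tetrasubstituted enoyl chloride may be slower than ketene dimerisation, the aryloxyalkyne is a weaker ketene partner than an alkoxyalkyne, and the phenol formed may be acylated by ketene still present. A methanolic KOH work-up would return acylated phenol, but if the annulation itself fails the diaryl ether would be made by copper-catalysed Ullmann coupling instead. This fallback sets out from phenol 5, which also supplies ring B. Ortho-bromination of 5 (NBS, catalytic i-Pr2NH, CH2Cl2, 0 °C), directed by the free OH to the position between OH and methyl, should give 2-bromo-6-isopropyl-4-methoxy-3-methylphenol F1. Benzylation (BnBr, K2CO3, DMF) should give 2-(benzyloxy)-3-bromo-1-isopropyl-5-methoxy-4-methylbenzene F2. Coupling of F2 with a second portion of 5 (CuI, picolinic acid, K3PO4, DMSO, 110 °C, conditions used for hindered diaryl ethers) rejoins the route at 24.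

2. Step 8. Enolisation of the ketone by the phosphonate anion and slow addition to the hindered carbonyl group may leave the olefination incomplete. The fallback sets out from ketone 15 and uses an aldol addition followed by elimination. The lithium enolate of commercial ethyl 2-(benzyloxy)acetate (CCOC(=O)COCc1ccccc1; LDA, THF, −78 °C) should add to 15 to give ethyl 2-(benzyloxy)-3-hydroxy-3,4-dimethylpentanoate F3 as a mixture of diastereomers. Acetylation (Ac2O, DMAP, Et3N) should give ethyl 3-acetoxy-2-(benzyloxy)-3,4-dimethylpentanoate F4. DBU in toluene at 80 °C then removes the acidic α-hydrogen and expels acetate (E1cB), which can only give the conjugated ester, and the route is rejoined at 16 as either alkene isomer.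

3. Step 5. The lithium aryloxyacetylide may decompose before C-methylation, or the methylation may stay incomplete. The fallback sets out from phenol 5 and avoids the acetylide. Copper-catalysed coupling of 5 with 1,1-dibromoprop-1-ene (CC=C(Br)Br; CuI, 2,2'-bipyridine, K3PO4, toluene, 110 °C) should replace the less hindered bromine and give 1-{[(Z)-1-bromoprop-1-en-1-yl]oxy}-2-isopropyl-4-methoxy-5-methylbenzene F5. Anti elimination of HBr (KOt-Bu, 1,4-dioxane, rt) then rejoins the route at 10.

**Further compounds**

F1 | step 11 | 2-bromo-6-isopropyl-4-methoxy-3-methylphenol | Oc1c(Br)c(C)c(OC)cc1C(C)C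
F2 | step 11 | 2-(benzyloxy)-3-bromo-1-isopropyl-5-methoxy-4-methylbenzene | CC(C)c1cc(OC)c(C)c(Br)c1OCc1ccccc1
F3 | step 8 | ethyl 2-(benzyloxy)-3-hydroxy-3,4-dimethylpentanoate (mixture of diastereomers) | CCOC(=O)C(OCc1ccccc1)C(C)(O)C(C)C
F4 | step 8 | ethyl 3-acetoxy-2-(benzyloxy)-3,4-dimethylpentanoate (mixture of diastereomers) | CCOC(=O)C(OCc1ccccc1)C(C)(OC(C)=O)C(C)C
F5 | step 5 | 1-{[(Z)-1-bromoprop-1-en-1-yl]oxy}-2-isopropyl-4-methoxy-5-methylbenzene | COc1cc(C(C)C)c(O/C(Br)=C/C)cc1C
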